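**Retrosynthetic overview**
- The target is the 2',2'-linked biaryl dimer of (−)-epigallocatechin. The last step is global hydrogenolysis of a dodecabenzyl ether, and both cis-3-hydroxyl groups come from hydride reduction of a bis(flavan-3-one).
- The two ketones come from Baeyer–Villiger excision of the formyl carbons of a bis(2H-chromene-3-carbaldehyde).
- Key step: both pyran rings (ring C) close in one operation. A biaryl bis-enal and two equivalents of a ring-A salicylaldehyde undergo amine-catalysed oxa-Michael addition, then intramolecular aldol condensation.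
- The bis-enal comes from Wittig homologation of a biaryl dialdehyde made by Ullmann homocoupling of 2-bromo-3,4,5-tris(benzyloxy)benzaldehyde. The salicylaldehyde comes from phloroglucinol in four steps.
- Ring order: rings A and B are bought as arenes, the B–B' biaryl bond is made first, and the two rings C are made last and together.

Assumption: theasinensin C has the (aR) biaryl axis. The SMILES cannot encode the axis, so it is given in the names only. The axis is not controlled in this route: the (aR) atropisomer is isolated by chromatography in step 9, which costs about half the material at that point.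

**Branch A (ring A)**

Step 1
Reactants: 1 phloroglucinol
Product: 2 benzene-1,3,5-triyl triacetate
Conditions: Ac2O, pyridine, 4-(dimethylamino)pyridine (cat.), 0 °C to rt
Reagents that add atoms: acetic anhydride, CC(=O)OC(C)=O
Why: Exhaustive O-acylation masks the three phenols so that the next step can release them one at a time.

Step 2
Reactants: 2 benzene-1,3,5-triyl triacetate
Product: 4 1,3,5-tris(benzyloxy)benzene, via sodium 3,5-bis(benzyloxy)phenolate 3 (not isolated)
Conditions: NaH, BnCl, DMF, 0 °C; H2O added dropwise, then rt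
Reagents that add atoms: benzyl chloride, ClCc1ccccc1
Why: One-pot acetate cleavage and Williamson etherification, in which NaOH formed slowly from NaH and water frees each aryloxide (the last one being 3) in the presence of excess BnCl, so O-benzylation outruns the C-benzylation that plagues free phloroglucinol.

Step 3
Reactants: 4 1,3,5-tris(benzyloxy)benzene
Product: 6 2,4,6-tris(benzyloxy)benzaldehyde, via aryl iminium chloride 5 (not isolated)
Conditions: POCl3, DMF, 0 °C to rt; then H2O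
Reagents that add atoms: N,N-dimethylformamide, CN(C)C=O; water, O
Why: Vilsmeier–Haack formylation of a very electron-rich arene whose three free positions are equivalent, and the iminium group of 5 deactivates the ring against a second formylation.

Step 4
Reactants: 6 2,4,6-tris(benzyloxy)benzaldehyde
Product: 7 4,6-bis(benzyloxy)-2-hydroxybenzaldehyde
Conditions: MgBr2·OEt2, toluene/Et2O, 80 °C; then 1 M HCl
Reagents that add atoms: none
Why: Chelation-directed ether cleavage, in which magnesium bound between the carbonyl and one ortho benzyloxy group activates only that ether for bromide attack, and the resulting magnesium phenoxide chelate shuts the reaction down after one debenzylation.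

**Branch B (rings B and the biaryl bond)**

Step 5
Reactants: 8 3,4,5-trihydroxybenzaldehyde
Product: 9 3,4,5-tris(benzyloxy)benzaldehyde
Conditions: BnBr, K2CO3, DMF, 60 °C, N2
Reagents that add atoms: benzyl bromide, BrCc1ccccc1
Why: Threefold Williamson etherification of acidic phenols, run under nitrogen because the pyrogallol anion is air-sensitive.

Step 6
Reactants: 9 3,4,5-tris(benzyloxy)benzaldehyde
Product: 10 2-bromo-3,4,5-tris(benzyloxy)benzaldehyde
Conditions: NBS, MeCN, rt, dark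
Reagents that add atoms: N-bromosuccinimide, O=C1CCC(=O)N1Br
Why: Electrophilic aromatic bromination at one of the two equivalent free positions (ortho and para to benzyloxy groups), with a polar medium and darkness to suppress benzylic radical bromination.

Step 7
Reactants: 10 2-bromo-3,4,5-tris(benzyloxy)benzaldehyde (2 equiv)
Product: 11 rac-4,4',5,5',6,6'-hexakis(benzyloxy)biphenyl-2,2'-dicarbaldehyde
Conditions: Cu bronze (activated), DMF, 150 °C, N2
Reagents that add atoms: none
Why: Ullmann reductive homocoupling, helped by the ortho formyl group, which gives a tetra-ortho-substituted biaryl that is configurationally stable but racemic.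

Step 8
Reactants: 11 rac-4,4',5,5',6,6'-hexakis(benzyloxy)biphenyl-2,2'-dicarbaldehyde
Product: 12 rac-(2E,2'E)-3,3'-[4,4',5,5',6,6'-hexakis(benzyloxy)biphenyl-2,2'-diyl]bis(prop-2-enal)
Conditions: Ph3P=CHCHO (2.5 equiv), toluene, 90 °C
Reagents that add atoms: (triphenylphosphoranylidene)acetaldehyde, O=CC=P(c1ccccc1)(c1ccccc1)c1ccccc1
Why: Double Wittig olefination with a stabilised formyl ylide gives the E enals, and the reaction is stopped at full conversion of 11 so that dienal over-homologation stays minor and is removed by chromatography.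

**Union and endgame**

Step 9
Reactants: 12 rac-(2E,2'E)-3,3'-[4,4',5,5',6,6'-hexakis(benzyloxy)biphenyl-2,2'-diyl]bis(prop-2-enal); 7 4,6-bis(benzyloxy)-2-hydroxybenzaldehyde (2.4 equiv)
Product: 15 (aR)-2,2'-[4,4',5,5',6,6'-hexakis(benzyloxy)biphenyl-2,2'-diyl]bis[(2R)-5,7-bis(benzyloxy)-2H-chromene-3-carbaldehyde], via open-chain bis(aryloxy aldehyde) 13 (not isolated), via bis(4-hydroxychromane-3-carbaldehyde) 14 (not isolated)
Conditions: (S)-2-[diphenyl(trimethylsilyloxy)methyl]pyrrolidine (30 mol %), 2-nitrobenzoic acid (30 mol %), toluene, rt, dark; then SiO2 chromatography (separates the aR from the aS atropisomer)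
Reagents that add atoms: none
Why: Iminium/enamine domino reaction in which the phenol of 7 adds to the β-carbon of each E-iminium ion on the face away from the CPh2(OSiMe3) group (standard shielding model, predicting 2R), the resulting enamine closes ring C by intramolecular aldol addition to the aryl aldehyde and dehydration makes the closure irreversible; running two catalyst-controlled events per molecule raises the enantiopurity of the C2-symmetric product statistically, while the axis is not controlled and is resolved by the chromatography.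

Step 10
Reactants: 15 (aR)-2,2'-[4,4',5,5',6,6'-hexakis(benzyloxy)biphenyl-2,2'-diyl]bis[(2R)-5,7-bis(benzyloxy)-2H-chromene-3-carbaldehyde]
Product: 17 (aR)-2,2'-[4,4',5,5',6,6'-hexakis(benzyloxy)biphenyl-2,2'-diyl]bis[(2R)-5,7-bis(benzyloxy)chroman-3-one], via bis(enol formate) 16 (not isolated)
Conditions: 30% H2O2, (2-O2NC6H4Se)2 (5 mol %), CH2Cl2, rt; then KHCO3 (cat.), MeOH, 0 °C
Reagents that add atoms: hydrogen peroxide, OO
Why: Baeyer–Villiger oxidation of an α-substituted cinnamaldehyde-type enal with migration of the electron-rich vinyl group gives the enol formate, and brief cold methanolysis frees the enol, which ketonises by protonation at C4 so that C2 is not touched.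

Step 11
Reactants: 17 (aR)-2,2'-[4,4',5,5',6,6'-hexakis(benzyloxy)biphenyl-2,2'-diyl]bis[(2R)-5,7-bis(benzyloxy)chroman-3-one]
Product: 18 (aR)-2,2'-[4,4',5,5',6,6'-hexakis(benzyloxy)biphenyl-2,2'-diyl]bis[(2R,3R)-5,7-bis(benzyloxy)chroman-3-ol]
Conditions: LiBH(s-Bu)3, LiBr, THF, −78 °C; then H2O
Reagents that add atoms: none
Why: Substrate-controlled reduction in which the bulky trialkylborohydride attacks each C3 carbonyl from the face opposite the C2 aryl group, setting the 2,3-cis (3R) alcohol as in the known flavan-3-one to epicatechin conversion, and low temperature keeps hydride delivery faster than enolisation towards C2.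

Step 12
Reactants: 18 (aR)-2,2'-[4,4',5,5',6,6'-hexakis(benzyloxy)biphenyl-2,2'-diyl]bis[(2R,3R)-5,7-bis(benzyloxy)chroman-3-ol]
Product: 19 theasinensin C
Conditions: H2 (1 atm), Pd(OH)2/C, THF/MeOH, rt; filtration and lyophilisation under argon
Reagents that add atoms: none
Why: Global hydrogenolysis of twelve benzyl aryl ethers under conditions that leave the chroman C2–O bond intact in catechin chemistry, with no stereocentre or the axis affected.

**Compound list**

1 | phloroglucinol (benzene-1,3,5-triol) | Oc1cc(O)cc(O)c1 | starting material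
2 | benzene-1,3,5-triyl triacetate | CC(=O)Oc1cc(OC(C)=O)cc(OC(C)=O)c1 | intermediate
3 | sodium 3,5-bis(benzyloxy)phenolate | [Na+].[O-]c1cc(OCc2ccccc2)cc(OCc2ccccc2)c1 | intermediate (not isolated)
4 | 1,3,5-tris(benzyloxy)benzene | C(Oc1cc(OCc2ccccc2)cc(OCc2ccccc2)c1)c1ccccc1 | intermediate
5 | N-[2,4,6-tris(benzyloxy)benzylidene]-N-methylmethanaminium chloride | C[N+](C)=Cc1c(OCc2ccccc2)cc(OCc2ccccc2)cc1OCc1ccccc1.[Cl-] | intermediate (not isolated)
6 | 2,4,6-tris(benzyloxy)benzaldehyde | O=Cc1c(OCc2ccccc2)cc(OCc2ccccc2)cc1OCc1ccccc1 | intermediate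
7 | 4,6-bis(benzyloxy)-2-hydroxybenzaldehyde | O=Cc1c(O)cc(OCc2ccccc2)cc1OCc1ccccc1 | intermediate
8 | 3,4,5-trihydroxybenzaldehyde | O=Cc1cc(O)c(O)c(O)c1 | starting material
9 | 3,4,5-tris(benzyloxy)benzaldehyde | O=Cc1cc(OCc2ccccc2)c(OCc2ccccc2)c(OCc2ccccc2)c1 | intermediate
10 | 2-bromo-3,4,5-tris(benzyloxy)benzaldehyde | O=Cc1cc(OCc2ccccc2)c(OCc2ccccc2)c(OCc2ccccc2)c1Br | intermediate
11 | rac-4,4',5,5',6,6'-hexakis(benzyloxy)biphenyl-2,2'-dicarbaldehyde | O=Cc1cc(OCc2ccccc2)c(OCc2ccccc2)c(OCc2ccccc2)c1-c1c(C=O)cc(OCc2ccccc2)c(OCc2ccccc2)c1OCc1ccccc1 | intermediate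
12 | rac-(2E,2'E)-3,3'-[4,4',5,5',6,6'-hexakis(benzyloxy)biphenyl-2,2'-diyl]bis(prop-2-enal) | O=C/C=C/c1cc(OCc2ccccc2)c(OCc2ccccc2)c(OCc2ccccc2)c1-c1c(/C=C/C=O)cc(OCc2ccccc2)c(OCc2ccccc2)c1OCc1ccccc1 | intermediate
13 | 3,3'-[4,4',5,5',6,6'-hexakis(benzyloxy)biphenyl-2,2'-diyl]bis{(3S)-3-[3,5-bis(benzyloxy)-2-formylphenoxy]propanal}, both axis isomers (3S here is the same spatial arrangement as 2R in 15) | O=CC[C@H](Oc1cc(OCc2ccccc2)cc(OCc2ccccc2)c1C=O)c1cc(OCc2ccccc2)c(OCc2ccccc2)c(OCc2ccccc2)c1-c1c([C@H](CC=O)Oc2cc(OCc3ccccc3)cc(OCc3ccccc3)c2C=O)cc(OCc2ccccc2)c(OCc2ccccc2)c1OCc1ccccc1 | intermediate (not isolated)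
14 | 2,2'-[4,4',5,5',6,6'-hexakis(benzyloxy)biphenyl-2,2'-diyl]bis[(2S)-5,7-bis(benzyloxy)-4-hydroxychromane-3-carbaldehyde], both axis isomers, C3/C4 epimer mixture (2S here is the same spatial arrangement as 2R in 15) | O=CC1C(O)c2c(OCc3ccccc3)cc(OCc3ccccc3)cc2O[C@@H]1c1cc(OCc2ccccc2)c(OCc2ccccc2)c(OCc2ccccc2)c1-c1c([C@H]2Oc3cc(OCc4ccccc4)cc(OCc4ccccc4)c3C(O)C2C=O)cc(OCc2ccccc2)c(OCc2ccccc2)c1OCc1ccccc1 | intermediate (not isolated)
15 | (aR)-2,2'-[4,4',5,5',6,6'-hexakis(benzyloxy)biphenyl-2,2'-diyl]bis[(2R)-5,7-bis(benzyloxy)-2H-chromene-3-carbaldehyde] | O=CC1=Cc2c(OCc3ccccc3)cc(OCc3ccccc3)cc2O[C@@H]1c1cc(OCc2ccccc2)c(OCc2ccccc2)c(OCc2ccccc2)c1-c1c([C@H]2Oc3cc(OCc4ccccc4)cc(OCc4ccccc4)c3C=C2C=O)cc(OCc2ccccc2)c(OCc2ccccc2)c1OCc1ccccc1 | intermediate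
16 | (aR)-[4,4',5,5',6,6'-hexakis(benzyloxy)biphenyl-2,2'-diyl]bis[(2R)-5,7-bis(benzyloxy)-2H-chromene-2,3-diyl] diformate (bis enol formate) | O=COC1=Cc2c(OCc3ccccc3)cc(OCc3ccccc3)cc2O[C@@H]1c1cc(OCc2ccccc2)c(OCc2ccccc2)c(OCc2ccccc2)c1-c1c([C@H]2Oc3cc(OCc4ccccc4)cc(OCc4ccccc4)c3C=C2OC=O)cc(OCc2ccccc2)c(OCc2ccccc2)c1OCc1ccccc1 | intermediate (not isolated)
17 | (aR)-2,2'-[4,4',5,5',6,6'-hexakis(benzyloxy)biphenyl-2,2'-diyl]bis[(2R)-5,7-bis(benzyloxy)chroman-3-one] | O=C1Cc2c(OCc3ccccc3)cc(OCc3ccccc3)cc2O[C@@H]1c1cc(OCc2ccccc2)c(OCc2ccccc2)c(OCc2ccccc2)c1-c1c([C@H]2Oc3cc(OCc4ccccc4)cc(OCc4ccccc4)c3CC2=O)cc(OCc2ccccc2)c(OCc2ccccc2)c1OCc1ccccc1 | intermediate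
18 | (aR)-2,2'-[4,4',5,5',6,6'-hexakis(benzyloxy)biphenyl-2,2'-diyl]bis[(2R,3R)-5,7-bis(benzyloxy)chroman-3-ol] (dodeca-O-benzyl theasinensin C) | O[C@@H]1Cc2c(OCc3ccccc3)cc(OCc3ccccc3)cc2O[C@@H]1c1cc(OCc2ccccc2)c(OCc2ccccc2)c(OCc2ccccc2)c1-c1c([C@H]2Oc3cc(OCc4ccccc4)cc(OCc4ccccc4)c3C[C@H]2O)cc(OCc2ccccc2)c(OCc2ccccc2)c1OCc1ccccc1 | intermediate
19 | theasinensin C, (aR) axis, (2R,3R) in both flavan units | Oc1cc(O)c2c(c1)O[C@H](c1cc(O)c(O)c(O)c1-c1c([C@H]3Oc4cc(O)cc(O)c4C[C@H]3O)cc(O)c(O)c1O)[C@H](O)C2 | target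

**Step count**

Total: 12 steps. Longest linear sequence: 8 steps (steps 5–8 then 9–12; steps 1–4 then 9–12 is equally long).

**Three steps most likely to fail**

Step 9 is the riskiest. The enal β-carbons carry a bulky ortho biaryl group, the aldehyde of 7 is electron-rich and slow in the aldol step, the catalyst may be mismatched with one axis isomer, and the 2H-chromene products can racemise by light-induced ring opening. The sense of induction is predicted from the shielding model, not from a measured case, and should be confirmed on the monomeric 3,4,5-tris(benzyloxy)cinnamaldehyde. The fallback sets out from 11 and uses a nitroalkene as the acceptor. Henry condensation of 11 with nitromethane (NH4OAc, AcOH, 100 °C) gives rac-2,2'-bis[(E)-2-nitroethenyl]-4,4',5,5',6,6'-hexakis(benzyloxy)biphenyl F1. Reaction of F1 with 7 under a proline-derived secondary amine, (S)-1-methyl-2-[(pyrrolidin-2-ylmethyl)sulfanyl]-1H-imidazole with salicylic acid, runs an oxa-Michael addition and an intramolecular nitro-aldol ring closure with loss of water. After separation of the axis isomers this gives the (aR)-bis[(2R)-5,7-bis(benzyloxy)-3-nitro-2H-chromene] F2. Which catalyst antipode gives 2R must be fixed on a monomeric model. Conjugate reduction with NaBH4 (THF/MeOH, 0 °C) gives the (aR)-bis[(2R)-5,7-bis(benzyloxy)-3-nitrochroman] F3. A Nef reaction (NaOMe, then aqueous TiCl3 buffered with NH4OAc) then gives the ketone, and the fallback comes back to the route at 17.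

Step 10 is the second risk. The perselenic oxidant can over-oxidise the electron-rich enol formate or ring A, and the flavan-3-one can epimerise at C2 during formate cleavage. The fallback sets out from 15 and removes the formyl group as carbon monoxide instead. Decarbonylation with stoichiometric RhCl(PPh3)3 (toluene, 90 °C) gives the (aR)-bis[(2S)-5,7-bis(benzyloxy)-2H-chromene] F4 (same spatial arrangement at C2; the descriptor changes by priority only). Hydroboration–oxidation (BH3·THF, then NaOH/H2O2) adds anti to the 2-aryl groups and gives the 2,3-trans diol, the (aR)-bis[(2R,3S)-5,7-bis(benzyloxy)chroman-3-ol] F5. Oxidation with 1,1,1-triacetoxy-1,1-dihydro-1,2-benziodoxol-3(1H)-one (Dess–Martin periodinane) under neutral conditions comes back to the route at 17.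

Step 7 is the third risk. Ullmann coupling to a tetra-ortho-substituted biaryl competes with hydrodebromination, and the aldehyde is exposed to 150 °C. The fallback sets out from 10 and replaces the copper-mediated reductive coupling by a palladium-catalysed cross-coupling. Miyaura borylation of 10 (bis(pinacolato)diboron, PdCl2(dppf), KOAc, dioxane, 90 °C) gives 3,4,5-tris(benzyloxy)-2-(4,4,5,5-tetramethyl-1,3,2-dioxaborolan-2-yl)benzaldehyde F6. Suzuki–Miyaura coupling of F6 with a second equivalent of 10 (Pd(OAc)2, 2-dicyclohexylphosphino-2',6'-dimethoxybiphenyl, K3PO4, toluene/H2O, 100 °C) comes back to the route at 11.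

**Further compounds**

F1 | step 9 | rac-2,2'-bis[(E)-2-nitroethenyl]-4,4',5,5',6,6'-hexakis(benzyloxy)biphenyl | [O-][N+](=O)/C=C/c1cc(OCc2ccccc2)c(OCc2ccccc2)c(OCc2ccccc2)c1-c1c(/C=C/[N+](=O)[O-])cc(OCc2ccccc2)c(OCc2ccccc2)c1OCc1ccccc1
F2 | step 9 | (aR)-2,2'-[4,4',5,5',6,6'-hexakis(benzyloxy)biphenyl-2,2'-diyl]bis[(2R)-5,7-bis(benzyloxy)-3-nitro-2H-chromene] | [O-][N+](=O)C1=Cc2c(OCc3ccccc3)cc(OCc3ccccc3)cc2O[C@@H]1c1cc(OCc2ccccc2)c(OCc2ccccc2)c(OCc2ccccc2)c1-c1c([C@H]2Oc3cc(OCc4ccccc4)cc(OCc4ccccc4)c3C=C2[N+](=O)[O-])cc(OCc2ccccc2)c(OCc2ccccc2)c1OCc1ccccc1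
F3 | step 9 | (aR)-2,2'-[4,4',5,5',6,6'-hexakis(benzyloxy)biphenyl-2,2'-diyl]bis[(2R)-5,7-bis(benzyloxy)-3-nitrochroman], C3 epimer mixture | [O-][N+](=O)C1Cc2c(OCc3ccccc3)cc(OCc3ccccc3)cc2O[C@@H]1c1cc(OCc2ccccc2)c(OCc2ccccc2)c(OCc2ccccc2)c1-c1c([C@H]2Oc3cc(OCc4ccccc4)cc(OCc4ccccc4)c3CC2[N+](=O)[O-])cc(OCc2ccccc2)c(OCc2ccccc2)c1OCc1ccccc1
F4 | step 10 | (aR)-2,2'-[4,4',5,5',6,6'-hexakis(benzyloxy)biphenyl-2,2'-diyl]bis[(2S)-5,7-bis(benzyloxy)-2H-chromene] | C1=Cc2c(OCc3ccccc3)cc(OCc3ccccc3)cc2O[C@@H]1c1cc(OCc2ccccc2)c(OCc2ccccc2)c(OCc2ccccc2)c1-c1c([C@H]2Oc3cc(OCc4ccccc4)cc(OCc4ccccc4)c3C=C2)cc(OCc2ccccc2)c(OCc2ccccc2)c1OCc1ccccc1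
F5 | step 10 | (aR)-2,2'-[4,4',5,5',6,6'-hexakis(benzyloxy)biphenyl-2,2'-diyl]bis[(2R,3S)-5,7-bis(benzyloxy)chroman-3-ol] | O[C@H]1Cc2c(OCc3ccccc3)cc(OCc3ccccc3)cc2O[C@@H]1c1cc(OCc2ccccc2)c(OCc2ccccc2)c(OCc2ccccc2)c1-c1c([C@H]2Oc3cc(OCc4ccccc4)cc(OCc4ccccc4)c3C[C@@H]2O)cc(OCc2ccccc2)c(OCc2ccccc2)c1OCc1ccccc1
F6 | step 7 | 3,4,5-tris(benzyloxy)-2-(4,4,5,5-tetramethyl-1,3,2-dioxaborolan-2-yl)benzaldehyde | O=Cc1cc(OCc2ccccc2)c(OCc2ccccc2)c(OCc2ccccc2)c1B1OC(C)(C)C(C)(C)O1
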